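**Retrosynthetic overview**

1. The target is a 6,6'-linked pair of 2,2-dimethyl-2H-chromenes: ring A (prenylated benzene) fused to pyran ring B, and ring C (hydroxylated benzene) fused to pyran ring D. The last operation removes a methoxymethyl (MOM) group from the C8 oxygen of ring C.
2. Key disconnection: the aryl–vinyl bonds C4–C4a of both pyran rings B and D are opened together, leading back to the bis(1,1-dimethylpropargyl) ether of a biphenyl-4,4'-diol. Forward, one double 6-endo-dig hydroarylation under monovalent gold catalysis closes both rings.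
3. Enabling feature: each pyran oxygen O1 sits on an aromatic carbon C8a whose one ortho position is blocked (C8: prenyl CH2 on ring A, oxygen substituent on ring C) and whose other ortho position C4a is a free, oxygen-activated CH. C4 is a terminal alkyne carbon and the gem-dimethyl carbon C2 folds the O–C2–C3≡C4 arm onto C4a.
4. The bis-ether comes from double O-propargylation of a biphenyl diol, made by Suzuki–Miyaura coupling of a 2-prenylphenol boronate (cross-metathesis, then borylation) with 4-bromo-2-(methoxymethoxy)phenol (MOM protection, then Baeyer–Villiger oxidation).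
5. Ring order: benzene rings A and C are purchased, the A–C bond is made first, and pyran rings B and D are closed last, in the same flask.

Key step: step 7

Assumption: 2-allyl-4-bromophenol (7) is taken as a catalogue compound; the target has no stereocentre, so no configuration has to be set.

**Route**

Step 1
Reactants: 1 4-bromo-2-hydroxybenzaldehyde; 2 chloromethyl methyl ether
Product: 3 4-bromo-2-(methoxymethoxy)benzaldehyde
Conditions: MOMCl, i-Pr2NEt, CH2Cl2, 0 °C to rt
Reagents that add atoms: chloromethyl methyl ether, COCCl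
Why: Williamson-type O-alkylation of the phenol by the reactive α-chloro ether should give the MOM acetal without touching the aldehyde, fixing the oxygen meta to bromine as the later C8 hydroxyl in a form that cannot migrate.

Step 2
Reactants: 3 4-bromo-2-(methoxymethoxy)benzaldehyde; 4 3-chloroperoxybenzoic acid
Product: 6 4-bromo-2-(methoxymethoxy)phenol, via 4-bromo-2-(methoxymethoxy)phenyl formate 5 (not isolated)
Conditions: mCPBA, CH2Cl2, 0 °C to rt; aqueous NaHCO3 wash; then crude formate, K2CO3 (cat.), MeOH, rt
Reagents that add atoms: 3-chloroperoxybenzoic acid, OOC(=O)c1cccc(Cl)c1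
Why: In this Baeyer–Villiger (Dakin-type) oxidation the electron-rich ortho-alkoxyaryl group should migrate in the Criegee intermediate to give the aryl formate, which mild methanolysis cleaves to the phenol para to bromine while the base-stable MOM acetal stays in place.

Step 3
Reactants: 7 2-allyl-4-bromophenol; 8 2-methylbut-2-ene
Product: 9 4-bromo-2-(3-methylbut-2-en-1-yl)phenol
Conditions: 2-methylbut-2-ene (excess), second-generation Grubbs catalyst RuCl2(=CHPh)(PCy3)(H2IMes) (3 mol %), CH2Cl2, 40 °C
Reagents that add atoms: 2-methylbut-2-ene, CC=C(C)C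
Why: Olefin cross-metathesis of the terminal allyl group with excess 2-methylbut-2-ene should install the trisubstituted prenyl alkene (no E/Z question), and the ruthenium carbene tolerates the free phenol and the aryl bromide.

Step 4
Reactants: 9 4-bromo-2-(3-methylbut-2-en-1-yl)phenol; 10 bis(pinacolato)diboron
Product: 11 2-(3-methylbut-2-en-1-yl)-4-(4,4,5,5-tetramethyl-1,3,2-dioxaborolan-2-yl)phenol
Conditions: B2pin2, Pd(dppf)Cl2 (3 mol %), KOAc, 1,4-dioxane, 90 °C
Reagents that add atoms: bis(pinacolato)diboron, CC1(C)OB(OC1(C)C)B1OC(C)(C)C(C)(C)O1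
Why: Miyaura borylation (oxidative addition of the aryl bromide to zerovalent palladium, acetate-assisted transmetalation with B2pin2, reductive elimination) should proceed with the weak base KOAc without affecting the phenol or the prenyl group.

Step 5
Reactants: 11 2-(3-methylbut-2-en-1-yl)-4-(4,4,5,5-tetramethyl-1,3,2-dioxaborolan-2-yl)phenol; 6 4-bromo-2-(methoxymethoxy)phenol
Product: 12 3-(methoxymethoxy)-3'-(3-methylbut-2-en-1-yl)-[1,1'-biphenyl]-4,4'-diol
Conditions: Pd(OAc)2 (3 mol %), SPhos (6 mol %), K3PO4, 1,4-dioxane/H2O, 80 °C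
Reagents that add atoms: none
Why: Suzuki–Miyaura cross-coupling with the electron-rich biaryl phosphane SPhos should allow oxidative addition into the electron-rich bromophenol and couple the two unprotected phenols, the MOM acetal and the prenyl alkene being inert to aqueous base.

Step 6
Reactants: 12 3-(methoxymethoxy)-3'-(3-methylbut-2-en-1-yl)-[1,1'-biphenyl]-4,4'-diol; 13 3-chloro-3-methylbut-1-yne (two equivalents incorporated)
Product: 14 3-(methoxymethoxy)-3'-(3-methylbut-2-en-1-yl)-4,4'-bis[(2-methylbut-3-yn-2-yl)oxy]-1,1'-biphenyl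
Conditions: 3-chloro-3-methylbut-1-yne (3 equiv), DBU (3.5 equiv), CuCl2·2H2O (1 mol %), MeCN, 0 °C to rt
Reagents that add atoms: 3-chloro-3-methylbut-1-yne, C#CC(C)(C)Cl
Why: Copper-catalysed propargylic etherification, in which a copper acetylide-derived electrophile is captured by the phenoxide at the tertiary carbon, is the standard entry to hindered aryl 1,1-dimethylpropargyl ethers and should alkylate both phenols in one operation, the non-migrating MOM group keeping the two oxygens of ring C distinct.

Step 7
Reactants: 14 3-(methoxymethoxy)-3'-(3-methylbut-2-en-1-yl)-4,4'-bis[(2-methylbut-3-yn-2-yl)oxy]-1,1'-biphenyl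
Product: 17 8-(methoxymethoxy)-2,2,2',2'-tetramethyl-8'-(3-methylbut-2-en-1-yl)-2H,2'H-6,6'-bichromene, via ring-B-closed mono-chromene 15 (not isolated), via ring-D-closed mono-chromene 16 (not isolated)
Conditions: Ph3PAuNTf2 (5 mol %), CH2Cl2, 4 Å MS, rt
Reagents that add atoms: none
Why: The cationic monovalent gold centre π-activates each terminal alkyne, the single free ortho carbon of the aryl ether (the later C4a) attacks the terminal alkyne carbon (the later C4) anti to gold in a Friedel–Crafts manner, the Wheland intermediate rearomatises by proton loss, and protodeauration of the vinyl–gold species releases the chromene and the catalyst. The closest known reaction type is the gold- or PtCl4-catalysed intramolecular hydroarylation of aryl propargyl ethers to 2H-chromenes, applied here to two arms of one molecule. Both pyran rings B and D are closed in the 6-endo-dig mode by forming their C4–C4a bonds; the 5-exo alternative would need attack at the internal alkyne carbon across the short O–CMe2 tether and is geometrically disfavoured, while the gem-dimethyl group (Thorpe–Ingold effect) favours the folded conformer. No stereocentre is created. Regioselectivity is secured because the second ortho position of each ether oxygen is substituted (prenyl CH2 on ring A, OMOM on ring C); chemoselectivity for the alkynes over the prenyl alkene rests on the alkynophilicity of the soft gold cation and on the six-membered arene attack being far easier than a seven-membered attack by the alkene, and the MOM group prevents the C8 oxygen from adding to the activated alkyne. The order of the two closures is immaterial, since both mono-chromenes 15 and 16 converge on 17.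

Step 8
Reactants: 17 8-(methoxymethoxy)-2,2,2',2'-tetramethyl-8'-(3-methylbut-2-en-1-yl)-2H,2'H-6,6'-bichromene
Product: 18 2,2,2',2'-tetramethyl-8'-(3-methylbut-2-en-1-yl)-2H,2'H-[6,6'-bichromen]-8-ol
Conditions: conc. aqueous HCl (cat.), MeOH/THF, 40 °C
Reagents that add atoms: none
Why: Acid-catalysed acetal exchange (MOM cleavage) with methanol as formaldehyde acceptor should free the C8 phenol; no hydroxyl lies ortho to the prenyl group, so chroman formation is not possible, and 2,2-dimethylchromenes are expected to tolerate dilute acid at mild temperature.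

**Compound list**

1 | 4-bromo-2-hydroxybenzaldehyde | O=Cc1ccc(Br)cc1O | starting material
2 | chloromethyl methyl ether | COCCl | starting material
3 | 4-bromo-2-(methoxymethoxy)benzaldehyde | O=Cc1ccc(Br)cc1OCOC | intermediate
4 | 3-chloroperoxybenzoic acid | OOC(=O)c1cccc(Cl)c1 | starting material
5 | 4-bromo-2-(methoxymethoxy)phenyl formate (not isolated) | O=COc1ccc(Br)cc1OCOC | intermediate
6 | 4-bromo-2-(methoxymethoxy)phenol | Oc1ccc(Br)cc1OCOC | intermediate
7 | 2-allyl-4-bromophenol | C=CCc1cc(Br)ccc1O | starting material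
8 | 2-methylbut-2-ene | CC=C(C)C | starting material
9 | 4-bromo-2-(3-methylbut-2-en-1-yl)phenol | CC(C)=CCc1cc(Br)ccc1O | intermediate
10 | bis(pinacolato)diboron | CC1(C)OB(OC1(C)C)B1OC(C)(C)C(C)(C)O1 | starting material
11 | 2-(3-methylbut-2-en-1-yl)-4-(4,4,5,5-tetramethyl-1,3,2-dioxaborolan-2-yl)phenol | CC(C)=CCc1cc(B2OC(C)(C)C(C)(C)O2)ccc1O | intermediate
12 | 3-(methoxymethoxy)-3'-(3-methylbut-2-en-1-yl)-[1,1'-biphenyl]-4,4'-diol | CC(C)=CCc1cc(-c2ccc(O)c(OCOC)c2)ccc1O | intermediate
13 | 3-chloro-3-methylbut-1-yne | C#CC(C)(C)Cl | starting material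
14 | 3-(methoxymethoxy)-3'-(3-methylbut-2-en-1-yl)-4,4'-bis[(2-methylbut-3-yn-2-yl)oxy]-1,1'-biphenyl | CC(C)=CCc1cc(-c2ccc(OC(C)(C)C#C)c(OCOC)c2)ccc1OC(C)(C)C#C | intermediate
15 | 6-{3-(methoxymethoxy)-4-[(2-methylbut-3-yn-2-yl)oxy]phenyl}-2,2-dimethyl-8-(3-methylbut-2-en-1-yl)-2H-chromene (ring B closed, not isolated) | CC(C)=CCc1cc(-c2ccc(OC(C)(C)C#C)c(OCOC)c2)cc2c1OC(C)(C)C=C2 | intermediate
16 | 8-(methoxymethoxy)-2,2-dimethyl-6-{3-(3-methylbut-2-en-1-yl)-4-[(2-methylbut-3-yn-2-yl)oxy]phenyl}-2H-chromene (ring D closed, not isolated) | CC(C)=CCc1cc(-c2cc(OCOC)c3c(c2)C=CC(C)(C)O3)ccc1OC(C)(C)C#C | intermediate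
17 | 8-(methoxymethoxy)-2,2,2',2'-tetramethyl-8'-(3-methylbut-2-en-1-yl)-2H,2'H-6,6'-bichromene | CC(C)=CCc1cc(-c2cc(OCOC)c3c(c2)C=CC(C)(C)O3)cc2c1OC(C)(C)C=C2 | intermediate
18 | 2,2,2',2'-tetramethyl-8'-(3-methylbut-2-en-1-yl)-2H,2'H-[6,6'-bichromen]-8-ol | CC(C)=CCc1cc(-c2cc(O)c3c(c2)C=CC(C)(C)O3)cc2c1OC(C)(C)C=C2 | target

**Step count and risks**

Total steps: 8. Longest linear sequence: 6 steps (steps 1, 2, 5, 6, 7, 8 from 1, or equally steps 3 to 8 from 7).

Steps most likely to fail:

Step 7. The gold-activated alkynes may be captured by the acetal oxygen or by the prenyl alkene instead of the arene, or the second cyclisation may stall through catalyst decomposition. The fallback avoids alkynes and π-acids altogether; it sets out from diol 12 and comes back to the route at 17. Diol 12 would be heated with 3-methylbut-2-enal (CC(C)=CC=O), PhB(OH)2 and catalytic propionic acid in toluene under azeotropic removal of water. Boron-templated ortho-selective C–C bond formation at the single free ortho CH of each phenol, elimination to an ortho-quinone methide and oxa-6π electrocyclisation should annulate both pyran rings. The two mono-annulated phenols, 4-[2,2-dimethyl-8-(3-methylbut-2-en-1-yl)-2H-chromen-6-yl]-2-(methoxymethoxy)phenol F1 and 4-[8-(methoxymethoxy)-2,2-dimethyl-2H-chromen-6-yl]-2-(3-methylbut-2-en-1-yl)phenol F2, would not be isolated and both go on to 17.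

Step 6. Double alkylation of two ortho-substituted phenols may stop at the mono-ether, and copper may promote oxidative coupling of the terminal alkynes. The fallback builds the alkyne by homologation; it sets out from 12 and comes back at 14. Double O-alkylation of 12 with ethyl 2-bromo-2-methylpropanoate (Cs2CO3, DMF, 60 °C) should give the bis(ethyl 2-aryloxy-2-methylpropanoate) F3. Partial reduction with DIBAL-H (CH2Cl2, −78 °C) should give the bis(2-aryloxy-2-methylpropanal) F4. Ohira–Bestmann alkynylation (dimethyl (1-diazo-2-oxopropyl)phosphonate, K2CO3, MeOH, rt) should then convert both aldehydes into the terminal alkynes of 14.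

Step 8. Acid may protonate the electron-rich chromene double bonds or the prenyl alkene during acetal cleavage, leading to solvent addition or oligomerisation. The fallback removes the acetal before any chromene exists and then closes the rings without a π-acid; it sets out from 14 and comes back at 18. Treatment of 14 with catalytic HCl in MeOH at rt should give the free phenol 3'-(3-methylbut-2-en-1-yl)-4,4'-bis[(2-methylbut-3-yn-2-yl)oxy]-[1,1'-biphenyl]-3-ol F5. Heating F5 in N,N-diethylaniline at 190 °C should trigger the thermal propargyl Claisen rearrangement, [1,5]-hydrogen shift and oxa-6π electrocyclisation cascade on both arms; this pericyclic sequence tolerates the free hydroxyl. It would pass through the mono-chromenes 5-[2,2-dimethyl-8-(3-methylbut-2-en-1-yl)-2H-chromen-6-yl]-2-[(2-methylbut-3-yn-2-yl)oxy]phenol F6 and 2,2-dimethyl-6-{3-(3-methylbut-2-en-1-yl)-4-[(2-methylbut-3-yn-2-yl)oxy]phenyl}-2H-chromen-8-ol F7, neither isolated, and should give 18 directly.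

**Further compounds**

F1 | step 7 | 4-[2,2-dimethyl-8-(3-methylbut-2-en-1-yl)-2H-chromen-6-yl]-2-(methoxymethoxy)phenol (not isolated) | CC(C)=CCc1cc(-c2ccc(O)c(OCOC)c2)cc2c1OC(C)(C)C=C2
F2 | step 7 | 4-[8-(methoxymethoxy)-2,2-dimethyl-2H-chromen-6-yl]-2-(3-methylbut-2-en-1-yl)phenol (not isolated) | CC(C)=CCc1cc(-c2cc(OCOC)c3c(c2)C=CC(C)(C)O3)ccc1O
F3 | step 6 | diethyl 2,2'-{[3-(methoxymethoxy)-3'-(3-methylbut-2-en-1-yl)-[1,1'-biphenyl]-4,4'-diyl]bis(oxy)}bis(2-methylpropanoate) | CC(C)=CCc1cc(-c2ccc(OC(C)(C)C(=O)OCC)c(OCOC)c2)ccc1OC(C)(C)C(=O)OCC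
F4 | step 6 | 2,2'-{[3-(methoxymethoxy)-3'-(3-methylbut-2-en-1-yl)-[1,1'-biphenyl]-4,4'-diyl]bis(oxy)}bis(2-methylpropanal) | CC(C)=CCc1cc(-c2ccc(OC(C)(C)C=O)c(OCOC)c2)ccc1OC(C)(C)C=O
F5 | step 8 | 3'-(3-methylbut-2-en-1-yl)-4,4'-bis[(2-methylbut-3-yn-2-yl)oxy]-[1,1'-biphenyl]-3-ol | CC(C)=CCc1cc(-c2ccc(OC(C)(C)C#C)c(O)c2)ccc1OC(C)(C)C#C
F6 | step 8 | 5-[2,2-dimethyl-8-(3-methylbut-2-en-1-yl)-2H-chromen-6-yl]-2-[(2-methylbut-3-yn-2-yl)oxy]phenol (not isolated) | CC(C)=CCc1cc(-c2ccc(OC(C)(C)C#C)c(O)c2)cc2c1OC(C)(C)C=C2
F7 | step 8 | 2,2-dimethyl-6-{3-(3-methylbut-2-en-1-yl)-4-[(2-methylbut-3-yn-2-yl)oxy]phenyl}-2H-chromen-8-ol (not isolated) | CC(C)=CCc1cc(-c2cc(O)c3c(c2)C=CC(C)(C)O3)ccc1OC(C)(C)C#C
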